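The six carbons of ring A (C4a, C5, C6, C7, C8, C8a), with OH on C5 and C8, amount to a doubly enolised 4a,8a-dihydro-1,4,5,8-tetraone, so the naphthazarin is cut at C4a–C5 and C8–C8a. A [4+2] addition of 2,5-bis(trimethylsilyloxy)furan to the free C=C of a 2-substituted 1,4-benzoquinone, then loss of hexamethyldisiloxane and two enolisations, should deliver the whole chromophore in one flask without redox or protecting-group steps. The partner for this step is the (R)-configured benzoquinone that already carries the quaternary cyclobutyl carbon and its angelate. Its single stereocentre is secured beforehand by resolving the tertiary carbinol.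

Key step: step 7

Remark: naphthazarins are fast-exchanging tautomers, so 16 is written in the tautomeric form of the target SMILES; which enantiomer of 5 is the (R) form has to be assigned (vibrational circular dichroism or anomalous-dispersion X-ray diffraction) before material is carried on from step 2.

Step 1
Reactants: 1 2-bromo-1,4-dimethoxybenzene; 2 2,2-dimethylcyclobutanone
Product: 5 rac-1-(2,5-dimethoxyphenyl)-2,2-dimethylcyclobutan-1-ol, via 2,5-dimethoxyphenyllithium 3 (not isolated), via racemic lithium alkoxide 4 (not isolated)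
Conditions: n-BuLi (1.05 equiv), THF, −78 °C; then 2, −78 → 0 °C; H2O
Reagents that add atoms: none
Why: Bromine–lithium exchange gives the aryllithium, which adds 1,2 to the strained and therefore electrophilic cyclobutanone carbonyl (organolithium addition to a ketone); the carbinol stereocentre forms without control, as a racemate.

Step 2
Reactants: 5 rac-1-(2,5-dimethoxyphenyl)-2,2-dimethylcyclobutan-1-ol
Product: 6 (R)-1-(2,5-dimethoxyphenyl)-2,2-dimethylcyclobutan-1-ol
Conditions: preparative SFC, amylose tris(3,5-dimethylphenylcarbamate) on silica, CO2/MeOH, 35 °C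
Reagents that add atoms: none
Why: Resolution of enantiomers by chromatography on a polysaccharide chiral stationary phase is dependable for aryl carbinols with a hydrogen-bond donor and is preferred here to an enantioselective aryl–metal addition, which is not established for α-quaternary cyclobutanones; the stereocentre is thus set by selection of the (R) enantiomer, identified as stated in the remark.

Step 3
Reactants: 7 angelic acid ((Z)-2-methylbut-2-enoic acid, 2 equiv)
Product: 8 angelic anhydride ((Z)-2-methylbut-2-enoic anhydride)
Conditions: DCC (0.5 equiv per acid), CH2Cl2, 0 °C → rt; filtration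
Reagents that add atoms: none
Why: Carbodiimide dehydration of a carboxylic acid to its symmetric anhydride, run without base or nucleophilic catalyst so that the (Z) double bond has no conjugate addition–elimination pathway to the (E) isomer.

Step 4
Reactants: 6 (R)-1-(2,5-dimethoxyphenyl)-2,2-dimethylcyclobutan-1-ol; 8 angelic anhydride
Product: 10 (R)-1-(2,5-dimethoxyphenyl)-2,2-dimethylcyclobutyl (Z)-2-methylbut-2-enoate, via lithium (R)-alkoxide 9 (not isolated)
Conditions: LiN(SiMe3)2 (1.1 equiv), THF, −78 → 0 °C; then 8 (1.3 equiv), 0 °C → rt; H2O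
Reagents that add atoms: none
Why: O-acylation of a preformed tertiary lithium alkoxide by a symmetric anhydride needs no pyridine-type nucleophile (the usual cause of angelate-to-tiglate isomerisation) and forms the acyl C–O bond only, so the (R) carbinol carbon is retained.

Step 5
Reactants: 10 (R)-1-(2,5-dimethoxyphenyl)-2,2-dimethylcyclobutyl (Z)-2-methylbut-2-enoate
Product: 11 (R)-1-(3,6-dioxocyclohexa-1,4-dien-1-yl)-2,2-dimethylcyclobutyl (Z)-2-methylbut-2-enoate
Conditions: (NH4)2Ce(NO3)6 (2.5 equiv), MeCN/H2O 2:1, 0 °C, short reaction time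
Reagents that add atoms: water, O
Why: Oxidative demethylation of a 1,4-dimethoxyarene by tetravalent cerium (two one-electron oxidations, water capture at the ipso carbons, loss of methanol) spares esters and electron-poor alkenes, and it is placed after the acylation because a free cyclobutanol would be ring-opened by the same oxidant.

Step 6
Reactants: 12 succinic anhydride
Product: 13 2,5-bis(trimethylsilyloxy)furan
Conditions: Me3SiCl (2.4 equiv), Et3N (2.4 equiv), ZnCl2 (cat.), MeCN, rt → 50 °C; filtration under N2, distillation under reduced pressure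
Reagents that add atoms: chlorotrimethylsilane, C[Si](C)(C)Cl
Why: Soft enolisation and O-silylation of both anhydride carbonyls (silyl enol ether formation) traps the aromatic 2,5-dioxygenated furan, a distillable, moisture-sensitive diene that is used directly.

Step 7
Reactants: 11 (R)-1-(3,6-dioxocyclohexa-1,4-dien-1-yl)-2,2-dimethylcyclobutyl (Z)-2-methylbut-2-enoate; 13 2,5-bis(trimethylsilyloxy)furan
Product: 16 (R)-1-(5,8-dihydroxy-1,4-dioxo-1,4-dihydronaphthalen-2-yl)-2,2-dimethylcyclobutyl (Z)-2-methylbut-2-enoate, via Diels–Alder adduct 14 (not isolated), via dihydrotetraone 15 (not isolated)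
Conditions: 13 (1.5 equiv), CH2Cl2, −78 → 0 °C; then THF/H2O/AcOH 8:1:1, 0 °C → rt
Reagents that add atoms: none
Why: The electron-rich disilyloxyfuran 13 adds as the 4π partner in a normal-demand [4+2] cycloaddition to the unsubstituted C=C of quinone 11, forming C4a–C5 and C8–C8a in one event, whether concerted or through a short-lived zwitterion that collapses to the same adduct 14. The closest known reaction type is the Diels–Alder reaction of 2,5-bis(trialkylsilyloxy)furans with quinones and other electron-poor dienophiles, whose 7-oxanorbornene adducts open to para-dioxygenated six-membered rings. Ring A closes by intermolecular [4+2] cycloaddition as the carbocycle of a 7-oxabicyclo[2.2.1]heptene; protodesilylation of one bridgehead silyl ketal then pushes the bridging oxygen onto the other bridgehead, loss of hexamethyldisiloxane leaves the 4a,8a-dihydro-1,4,5,8-tetraone 15, and two enolisations, driven by aromatisation and the two O–H···O=C hydrogen bonds, give 16. No new stereocentre survives, since C4a, C5, C8 and C8a all end trigonal, so endo/exo and facial selectivity are irrelevant and the quaternary (R) carbon is not touched. The selectivity needed is site selectivity: the substituted quinone C=C (C2=C3 of the product) is trisubstituted and shielded by the fully substituted cyclobutyl carbon, so addition there would have to build a quaternary centre beside it, while the angelate C=C is trisubstituted and only singly activated. Because quinone and furan together already stand at the oxidation level of the naphthazarin, no oxidant, reductant or phenol protection is needed and the (Z) ester never meets a Lewis acid.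

Compound list
1 | 2-bromo-1,4-dimethoxybenzene | COc1ccc(OC)c(Br)c1 | starting material
2 | 2,2-dimethylcyclobutanone | CC1(C)CCC1=O | starting material
3 | 2,5-dimethoxyphenyllithium | [Li]c1cc(OC)ccc1OC | intermediate
4 | lithium 1-(2,5-dimethoxyphenyl)-2,2-dimethylcyclobutan-1-olate (racemic) | [Li]OC1(c2cc(OC)ccc2OC)CCC1(C)C | intermediate
5 | rac-1-(2,5-dimethoxyphenyl)-2,2-dimethylcyclobutan-1-ol | OC1(c2cc(OC)ccc2OC)CCC1(C)C | intermediate
6 | (R)-1-(2,5-dimethoxyphenyl)-2,2-dimethylcyclobutan-1-ol | O[C@]1(c2cc(OC)ccc2OC)CCC1(C)C | intermediate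
7 | angelic acid, (Z)-2-methylbut-2-enoic acid | C/C=C(/C)C(=O)O | starting material
8 | angelic anhydride, (Z)-2-methylbut-2-enoic anhydride | C/C=C(/C)C(=O)OC(=O)/C(C)=C\C | intermediate
9 | lithium (R)-1-(2,5-dimethoxyphenyl)-2,2-dimethylcyclobutan-1-olate | [Li]O[C@]1(c2cc(OC)ccc2OC)CCC1(C)C | intermediate
10 | (R)-1-(2,5-dimethoxyphenyl)-2,2-dimethylcyclobutyl (Z)-2-methylbut-2-enoate | C/C=C(/C)C(=O)O[C@]1(c2cc(OC)ccc2OC)CCC1(C)C | intermediate
11 | (R)-1-(3,6-dioxocyclohexa-1,4-dien-1-yl)-2,2-dimethylcyclobutyl (Z)-2-methylbut-2-enoate | C/C=C(/C)C(=O)O[C@]1(C2=CC(=O)C=CC2=O)CCC1(C)C | intermediate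
12 | succinic anhydride | O=C1CCC(=O)O1 | starting material
13 | 2,5-bis(trimethylsilyloxy)furan | C[Si](C)(C)Oc1ccc(O[Si](C)(C)C)o1 | intermediate
14 | (R)-1-[5,8-epoxy-1,4-dioxo-5,8-bis(trimethylsilyloxy)-1,4,4a,5,8,8a-hexahydronaphthalen-2-yl]-2,2-dimethylcyclobutyl (Z)-2-methylbut-2-enoate (Diels–Alder adduct, mixture of diastereomers at C4a, C5, C8, C8a) | C/C=C(/C)C(=O)O[C@]1(C2=CC(=O)C3C(C2=O)C4(O[Si](C)(C)C)C=CC3(O[Si](C)(C)C)O4)CCC1(C)C | intermediate
15 | (R)-2,2-dimethyl-1-(1,4,5,8-tetraoxo-1,4,4a,5,8,8a-hexahydronaphthalen-2-yl)cyclobutyl (Z)-2-methylbut-2-enoate (4a,8a-dihydro tetraone) | C/C=C(/C)C(=O)O[C@]1(C2=CC(=O)C3C(C2=O)C(=O)C=CC3=O)CCC1(C)C | intermediate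
16 | (R)-1-(5,8-dihydroxy-1,4-dioxo-1,4-dihydronaphthalen-2-yl)-2,2-dimethylcyclobutyl (Z)-2-methylbut-2-enoate | C/C=C(/C)C(=O)O[C@]1(C2=CC(=O)c3c(O)ccc(O)c3C2=O)CCC1(C)C | target

Total step count: 7. Longest linear sequence: 5 steps (1, 2, 4, 5, 7); steps 3 and 6 prepare the two reagents.

Steps most likely to fail

Step 7. The very electron-rich furan may add to the quinone in a conjugate (Mukaiyama–Michael-type) sense or transfer an electron instead of cycloadding, or the adduct may enolise early and undergo redox exchange with unreacted quinone. In the fallback, ring A is brought in as a protected arene and the naphthazarin is released oxidatively. Setting out from ketone 2, 2-bromo-1,4,5,8-tetramethoxynaphthalene F1 (NBS bromination of 1,4,5,8-tetramethoxynaphthalene in MeCN) is lithiated with n-BuLi at −78 °C and added to 2 to give rac-2,2-dimethyl-1-(1,4,5,8-tetramethoxynaphthalen-2-yl)cyclobutan-1-ol F2. Resolution as in step 2 should give the (R) carbinol F3, and acylation with 8 as in step 4 the angelate F4. (NH4)2Ce(NO3)6 in MeCN/H2O should oxidise one ring to the dimethoxynaphthoquinone F5 (drawn oxidised in the unsubstituted ring; the ring isomer would converge). AgO in dilute HNO3 should then oxidise the second ring to the naphthalene-1,4,5,8-tetraone F6, and Na2S2O4 should reduce F6 to 16, where the route is rejoined. This oxidise-then-reduce release of a naphthazarin from its tetramethyl ether is established chemistry and uses no Lewis acid.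

Step 4. Acylation of the hindered tertiary alkoxide may be slow enough for γ-deprotonation of the anhydride or (Z)-to-(E) isomerisation to intervene. In the fallback, the (Z) alkene is built after the ester bond. Setting out from 6, DCC coupling with 2-[bis(2,2,2-trifluoroethoxy)phosphoryl]propanoic acid (acyl transfer through the phosphoryl ketene, which tolerates tertiary alcohols) would give (R)-1-(2,5-dimethoxyphenyl)-2,2-dimethylcyclobutyl 2-[bis(2,2,2-trifluoroethoxy)phosphoryl]propanoate F7. Still–Gennari olefination (KN(SiMe3)2, 18-crown-6, THF, −78 °C, acetaldehyde) should then form the (Z)-trisubstituted enoate, which is 10, where the route is rejoined.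

Step 5. While the ring is still an electron-rich arene in the acidic medium, the tertiary benzylic C–O bond may ionise, or the strained benzylic C–C bond may cleave in the arene radical cation. In the fallback, the oxidation is done under basic conditions and the acid is applied only afterwards. Setting out from 10, anodic oxidation (carbon anode, undivided cell, KOH/MeOH, 0 °C) should trap the oxidised ring as the quinone bisketal (R)-2,2-dimethyl-1-(3,3,6,6-tetramethoxycyclohexa-1,4-dien-1-yl)cyclobutyl (Z)-2-methylbut-2-enoate F8. Hydrolysis with dilute aqueous acid in acetone, now on a ring that can no longer stabilise a benzylic cation, should give 11, where the route is rejoined.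

Further compounds
F1 | step 7 | 2-bromo-1,4,5,8-tetramethoxynaphthalene | COc1ccc(OC)c2c(OC)c(Br)cc(OC)c12
F2 | step 7 | rac-2,2-dimethyl-1-(1,4,5,8-tetramethoxynaphthalen-2-yl)cyclobutan-1-ol | COc1ccc(OC)c2c(OC)c(C3(O)CCC3(C)C)cc(OC)c12
F3 | step 7 | (R)-2,2-dimethyl-1-(1,4,5,8-tetramethoxynaphthalen-2-yl)cyclobutan-1-ol | O[C@]1(c2cc(OC)c3c(OC)ccc(OC)c3c2OC)CCC1(C)C
F4 | step 7 | (R)-2,2-dimethyl-1-(1,4,5,8-tetramethoxynaphthalen-2-yl)cyclobutyl (Z)-2-methylbut-2-enoate | C/C=C(/C)C(=O)O[C@]1(c2cc(OC)c3c(OC)ccc(OC)c3c2OC)CCC1(C)C
F5 | step 7 | (R)-1-(1,4-dimethoxy-5,8-dioxo-5,8-dihydronaphthalen-2-yl)-2,2-dimethylcyclobutyl (Z)-2-methylbut-2-enoate | C/C=C(/C)C(=O)O[C@]1(c2cc(OC)c3C(=O)C=CC(=O)c3c2OC)CCC1(C)C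
F6 | step 7 | (R)-2,2-dimethyl-1-(1,4,5,8-tetraoxo-1,4,5,8-tetrahydronaphthalen-2-yl)cyclobutyl (Z)-2-methylbut-2-enoate | C/C=C(/C)C(=O)O[C@]1(C2=CC(=O)C3=C(C2=O)C(=O)C=CC3=O)CCC1(C)C
F7 | step 4 | (R)-1-(2,5-dimethoxyphenyl)-2,2-dimethylcyclobutyl 2-[bis(2,2,2-trifluoroethoxy)phosphoryl]propanoate (both epimers at the phosphonate carbon) | CC(C(=O)O[C@]1(c2cc(OC)ccc2OC)CCC1(C)C)P(=O)(OCC(F)(F)F)OCC(F)(F)F
F8 | step 5 | (R)-2,2-dimethyl-1-(3,3,6,6-tetramethoxycyclohexa-1,4-dien-1-yl)cyclobutyl (Z)-2-methylbut-2-enoate | C/C=C(/C)C(=O)O[C@]1(C2=CC(OC)(OC)C=CC2(OC)OC)CCC1(C)C
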